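**Plan**

- Aryl positions follow the target: C-1 carries the chain, C-2 and C-4 the hydroxyls, C-3 the methoxy group. The retrosynthesis first cuts the ester C(acyl)–O(octadecyl) bond together with an O-acetyl bond on O-4. This leads back to octadecan-1-ol and an acetyl-protected, lactonised form of the acid.
- The enabling feature is that the hydroxyl on C-2 is ortho to the three-carbon acyl chain on C-1. The benzene ring, O-2 and the chain are therefore an opened 3,4-dihydrocoumarin (six-membered lactone fused to the arene). That lactone is the five-membered ketone ring of a 1-indanone with one oxygen inserted between the carbonyl carbon and the ring-fusion aryl carbon. The second cut is thus the aryl C-2–O bond.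
- The third cut is the aryl C-2–C(acyl) bond of the indanone, plus a C-6–Br blocking bond. This leads back to O-acetylated dihydroferulic acid, which already holds the 3-methoxy-4-oxy pattern.
- Forward: acetylate O-4, brominate para to the methoxy group (C-6), close the five-membered ketone ring onto C-2 by Friedel–Crafts acylation, and remove the bromine. The ring is then expanded to the six-membered lactone by Baeyer–Villiger oxidation. Last, sodium octadecan-1-olate opens the lactone and removes the acetyl group in one operation, which joins the C18 chain.
- Stereochemistry: the target has no stereocenter and no stereogenic double bond, so nothing has to be set.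

Key step: step 5

**Route**

Step 1
Reactants: 1 3-(4-hydroxy-3-methoxyphenyl)propanoic acid (dihydroferulic acid)
Product: 2 3-(4-acetoxy-3-methoxyphenyl)propanoic acid
Conditions: Ac2O, pyridine, DMAP (cat.), 0 °C to rt; aq. HCl work-up
Reagents that add atoms: acetic anhydride, CC(=O)OC(C)=O
Why: O-Acetylation of the phenol (nucleophilic acyl substitution) is routine, the carboxyl group returns as the free acid on aqueous work-up, and the ester turns the phenol oxygen into a weak donor so that the methoxy group alone steers the next substitution.

Step 2
Reactants: 2 3-(4-acetoxy-3-methoxyphenyl)propanoic acid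
Product: 3 3-(4-acetoxy-2-bromo-5-methoxyphenyl)propanoic acid
Conditions: Br2, NaOAc, AcOH, rt
Reagents that add atoms: bromine, BrBr
Why: Electrophilic aromatic bromination should go para to the methoxy group, the strongest donor, at the carbon that is also ortho to the alkyl chain, as is usual for O-acylated guaiacol derivatives, while the carbon between chain and methoxy group is crowded and the carbon next to the acetoxy group is the least activated.

Step 3
Reactants: 3 3-(4-acetoxy-2-bromo-5-methoxyphenyl)propanoic acid
Product: 4 6-acetoxy-4-bromo-7-methoxy-2,3-dihydro-1H-inden-1-one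
Conditions: P2O5 in MeSO3H (1:10 w/w), 50 °C; ice-water quench
Reagents that add atoms: none
Why: Intramolecular Friedel–Crafts acylation through the acylium ion can reach only the two ring carbons ortho to the chain, one of which now carries bromine, so the five-membered ketone ring should close on the carbon next to the methoxy group, whose ortho donor effect suffices, as in the bromine-blocked route to 7-alkoxyindan-1-ones.

Step 4
Reactants: 4 6-acetoxy-4-bromo-7-methoxy-2,3-dihydro-1H-inden-1-one
Product: 5 6-acetoxy-7-methoxy-2,3-dihydro-1H-inden-1-one
Conditions: H2 (1 atm), 10% Pd/C, Et3N, EtOAc, rt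
Reagents that add atoms: none
Why: Palladium-catalysed hydrogenolysis of the aryl C–Br bond (hydrodehalogenation) is fast at atmospheric pressure when a base takes up the HBr, and under these mild conditions neither the aryl ketone nor the aryl acetate should be reduced or cleaved.

Step 5
Reactants: 5 6-acetoxy-7-methoxy-2,3-dihydro-1H-inden-1-one
Product: 7 7-acetoxy-8-methoxy-3,4-dihydro-2H-chromen-2-one, via peroxyhemiketal adduct 6 (not isolated)
Conditions: mCPBA (1.5 equiv), TsOH·H2O (10 mol %), CH2Cl2, 0 °C to rt, dark
Reagents that add atoms: meta-chloroperoxybenzoic acid, OOC(=O)c1cccc(Cl)c1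
Why: Addition of the peroxy acid to the acid-activated carbonyl gives adduct 6, in which the C-1–C-7a bond can align anti to the weak O–O bond; C-7a then moves onto the proximal peroxide oxygen while 3-chlorobenzoate departs, which creates the aryl C–O bond. The closest known reaction type is the Baeyer–Villiger oxidation of 1-indanones to 3,4-dihydrocoumarins. The six-membered lactone arises by ring expansion of the five-membered ketone through this 1,2-shift and not by a cyclization, and no stereocenter is formed. The step needs migration of the ring-fusion aryl carbon in preference to the C-2 methylene; aryl groups outrank primary alkyl groups in this rearrangement, and the methoxy group ortho to the migrating carbon stabilises the positive charge that develops on it. The bromine is removed beforehand so that it does not lower the electron density of the migrating ring, and the acetate keeps the phenol oxygen out of reach of the peracid.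

Step 6
Reactants: 7 7-acetoxy-8-methoxy-3,4-dihydro-2H-chromen-2-one; 8 octadecan-1-ol
Product: 11 octadecyl 3-(2,4-dihydroxy-3-methoxyphenyl)propanoate, via sodium octadecan-1-olate 9 (not isolated), via disodium bis(phenoxide) of the target 10 (not isolated)
Conditions: 8 (2.5 equiv), NaH (2.3 equiv), THF, 0 to 40 °C; then 7, 0 °C to rt, argon; AcOH, 0 °C
Reagents that add atoms: none
Why: Transesterification by alkoxide (nucleophilic acyl substitution at two aryl esters) should open the lactone to the octadecyl ester and remove the acetyl group as octadecyl acetate, each event being driven by exchange of an alkoxide for a far less basic phenoxide so that the ring-opened ester does not revert, and since octadecanolate is the only alkoxide present any further ester exchange is degenerate.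

**Compound list**

1 | 3-(4-hydroxy-3-methoxyphenyl)propanoic acid (dihydroferulic acid) | COc1cc(CCC(=O)O)ccc1O | starting material
2 | 3-(4-acetoxy-3-methoxyphenyl)propanoic acid | COc1cc(CCC(=O)O)ccc1OC(C)=O | intermediate
3 | 3-(4-acetoxy-2-bromo-5-methoxyphenyl)propanoic acid | COc1cc(CCC(=O)O)c(Br)cc1OC(C)=O | intermediate
4 | 6-acetoxy-4-bromo-7-methoxy-2,3-dihydro-1H-inden-1-one | COc1c(OC(C)=O)cc(Br)c2c1C(=O)CC2 | intermediate
5 | 6-acetoxy-7-methoxy-2,3-dihydro-1H-inden-1-one | COc1c(OC(C)=O)ccc2c1C(=O)CC2 | intermediate
6 | 6-acetoxy-1-hydroxy-7-methoxy-2,3-dihydro-1H-inden-1-yl 3-chlorobenzenecarboperoxoate (peroxyhemiketal adduct, racemic) | COc1c(OC(C)=O)ccc2c1C(O)(OOC(=O)c1cccc(Cl)c1)CC2 | intermediate (not isolated)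
7 | 7-acetoxy-8-methoxy-3,4-dihydro-2H-chromen-2-one | COc1c(OC(C)=O)ccc2c1OC(=O)CC2 | intermediate
8 | octadecan-1-ol | CCCCCCCCCCCCCCCCCCO | starting material
9 | sodium octadecan-1-olate | CCCCCCCCCCCCCCCCCC[O-].[Na+] | intermediate (not isolated)
10 | disodium 2-methoxy-4-[3-(octadecyloxy)-3-oxopropyl]benzene-1,3-diolate | CCCCCCCCCCCCCCCCCCOC(=O)CCc1ccc([O-])c(OC)c1[O-].[Na+].[Na+] | intermediate (not isolated)
11 | octadecyl 3-(2,4-dihydroxy-3-methoxyphenyl)propanoate | CCCCCCCCCCCCCCCCCCOC(=O)CCc1ccc(O)c(OC)c1O | target

**Step count**

Total steps: 6. Longest linear sequence: 6 steps (1 to 11).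

**Steps most likely to fail**

Step 5. Addition of the peracid to a carbonyl that is flanked by, and conjugated with, the methoxy group may be slow. The acetoxy group, meta to the migrating carbon, withdraws electron density, so shift of the methylene carbon or acid-promoted loss of the acetyl group may compete with the aryl shift. The fallback changes the substrate to a donor-substituted one and separates deprotection from ester formation. It sets out from 5:
- Methanolysis of the acetate (K2CO3, MeOH, rt) gives 6-hydroxy-7-methoxy-2,3-dihydro-1H-inden-1-one F1.
- O-Benzylation (benzyl bromide, K2CO3, DMF) gives 6-(benzyloxy)-7-methoxy-2,3-dihydro-1H-inden-1-one F2, whose ether oxygen cannot be lost to acid or peracid.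
- Oxidation with mCPBA should then give 7-(benzyloxy)-8-methoxy-3,4-dihydro-2H-chromen-2-one F3.
- One equivalent of alkoxide 9 in THF, then acetic acid, opens the lactone to octadecyl 3-[4-(benzyloxy)-2-hydroxy-3-methoxyphenyl]propanoate F4.
- Hydrogenolysis (H2, 10% Pd/C, EtOAc) comes back to the route at 11.

Step 3. The acylation has to take place at a carbon with two meta acceptors (bromine and acetoxy), so warming is needed. In the warm strong acid the acetyl group may be cleaved or transferred to carbon, or the acylium ion may attack the bromine-bearing carbon. The fallback separates activation from ring closure and runs the closure cold. It sets out from 3: oxalyl chloride with catalytic DMF in CH2Cl2 gives 3-(4-acetoxy-2-bromo-5-methoxyphenyl)propanoyl chloride F5. Friedel–Crafts acylation of this acid chloride with SnCl4 in CH2Cl2 at 0 °C comes back to the route at 4.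

Step 6. The hydroxy ester may close back to the lactone with loss of octadecanol during acidification or chromatography, cleavage of the acetate may remain incomplete, and the waxy by-products may hamper purification. The fallback forms the ester bond by alkylation at carbon instead of acyl transfer, so no equilibrium with the lactone is involved. It sets out from 7: saponification of both aryl esters (LiOH, aqueous THF, argon) and careful acidification to pH 4 at 0 °C gives 3-(2,4-dihydroxy-3-methoxyphenyl)propanoic acid F6. KHCO3 deprotonates only the carboxyl group, and SN2 alkylation of the carboxylate with 1-bromooctadecane in DMF at 50 °C comes back to the route at 11.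

**Further compounds**

F1 | step 5 | 6-hydroxy-7-methoxy-2,3-dihydro-1H-inden-1-one | COc1c(O)ccc2c1C(=O)CC2
F2 | step 5 | 6-(benzyloxy)-7-methoxy-2,3-dihydro-1H-inden-1-one | COc1c(OCc2ccccc2)ccc2c1C(=O)CC2
F3 | step 5 | 7-(benzyloxy)-8-methoxy-3,4-dihydro-2H-chromen-2-one | COc1c(OCc2ccccc2)ccc2c1OC(=O)CC2
F4 | step 5 | octadecyl 3-[4-(benzyloxy)-2-hydroxy-3-methoxyphenyl]propanoate | CCCCCCCCCCCCCCCCCCOC(=O)CCc1ccc(OCc2ccccc2)c(OC)c1O
F5 | step 3 | 3-(4-acetoxy-2-bromo-5-methoxyphenyl)propanoyl chloride | COc1cc(CCC(Cl)=O)c(Br)cc1OC(C)=O
F6 | step 6 | 3-(2,4-dihydroxy-3-methoxyphenyl)propanoic acid | COc1c(O)ccc(CCC(=O)O)c1O
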